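**Plan**

- Ring A is numbered C1 (quinone methide carbon), C2 (ring D, the 2,4-dihydroxyphenyl group), C3-H, C4-H, C5 (CH2OH), C6 (arylethynyl). Ring D and the diaryl carbon sit on the adjacent carbons C2 and C1, and C1 lies next to the inductively withdrawing sp carbon on C6, so both bonds can be cut at once back to a polarised C1–C2 aryne.
- Cuts, in retrosynthetic order: (a) quinone methide and free hydroxyls back to a MOM/TBS-protected triaryl carbinol; (b) the C2–C1' biaryl bond and the C1–carbinol bond back to a 4-fluoro-2-alkynylbenzyl silyl ether, a ring D aryllithium and a 4,4'-dioxygenated benzophenone; (c) the C6–C(sp) bond by Sonogashira disconnection.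
- Forward: the arylalkyne is made and coupled to 2-bromo-4-fluorobenzaldehyde; reduction and silylation give the fluoroarene; the three partners are joined in one flask; acid then frees the phenols, the benzylic alcohol and the quinone methide. No ring is formed at any stage; all five rings are purchased.
- Stereochemistry: the target has no stereocentre and no stereogenic double bond (the dienone ring is symmetric), so nothing has to be set.

Key step: step 9

Assumption: selaginellin F is taken to persist as the open quinone methide drawn, not as the isomeric 6H-benzo[c]chromene that closure of the ring D 2-hydroxyl onto the methide carbon would give; any such closure should be reversible in dilute acid.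

**Route**

Step 1
Reactants: 1 4-iodophenol
Product: 2 1-iodo-4-(methoxymethoxy)benzene
Conditions: NaH, DMF, 0 °C; MOMCl, 0 °C to rt
Reagents that add atoms: chloromethyl methyl ether, COCCl
Why: O-alkylation of the sodium phenoxide with the highly reactive α-chloro ether (Williamson-type etherification) should give the MOM ether cleanly.

Step 2
Reactants: 2 1-iodo-4-(methoxymethoxy)benzene, 3 ethynyltrimethylsilane
Product: 4 {[4-(methoxymethoxy)phenyl]ethynyl}trimethylsilane
Conditions: Pd(PPh3)2Cl2 (cat.), CuI (cat.), Et3N, THF, rt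
Reagents that add atoms: none
Why: Sonogashira coupling of an aryl iodide, which adds readily to zerovalent palladium at room temperature, with the copper acetylide of a silyl-capped alkyne.

Step 3
Reactants: 4 {[4-(methoxymethoxy)phenyl]ethynyl}trimethylsilane
Product: 5 1-ethynyl-4-(methoxymethoxy)benzene
Conditions: K2CO3 (0.2 equiv), MeOH, rt
Reagents that add atoms: none
Why: Base-catalysed methanolysis of the C(sp)–Si bond (protodesilylation) frees the terminal alkyne, and the aryl MOM ether is stable to base.

Step 4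
Reactants: 5 1-ethynyl-4-(methoxymethoxy)benzene, 6 2-bromo-4-fluorobenzaldehyde
Product: 7 4-fluoro-2-{[4-(methoxymethoxy)phenyl]ethynyl}benzaldehyde
Conditions: Pd(PPh3)2Cl2 (cat.), CuI (cat.), Et3N, THF, 55 °C, degassed
Reagents that add atoms: none
Why: Sonogashira coupling at the C–Br bond, which the ortho formyl group activates towards oxidative addition to zerovalent palladium, while the C–F bond is inert.

Step 5
Reactants: 7 4-fluoro-2-{[4-(methoxymethoxy)phenyl]ethynyl}benzaldehyde
Product: 8 (4-fluoro-2-{[4-(methoxymethoxy)phenyl]ethynyl}phenyl)methanol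
Conditions: NaBH4, MeOH/THF, 0 °C
Reagents that add atoms: none
Why: Borohydride reduction of the aldehyde is chemoselective and leaves the alkyne, the aryl fluoride and the acetal untouched.

Step 6
Reactants: 8 (4-fluoro-2-{[4-(methoxymethoxy)phenyl]ethynyl}phenyl)methanol
Product: 9 tert-butyl[(4-fluoro-2-{[4-(methoxymethoxy)phenyl]ethynyl}benzyl)oxy]dimethylsilane
Conditions: TBSCl, imidazole, DMF, rt
Reagents that add atoms: tert-butyldimethylsilyl chloride, CC(C)(C)[Si](C)(C)Cl
Why: Imidazole-promoted silylation of an unhindered primary alcohol gives a silyl ether that tolerates the amide base and the aryllithiums of step 9.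

Step 7
Reactants: 10 4-bromoresorcinol
Product: 11 1-bromo-2,4-bis(methoxymethoxy)benzene
Conditions: NaH (2.4 equiv), DMF, 0 °C; MOMCl, 0 °C to rt
Reagents that add atoms: chloromethyl methyl ether, COCCl
Why: Double Williamson-type O-alkylation of the bis-phenoxide installs the acetal groups, of which the ortho one will later stabilise the aryllithium by chelation.

Step 8
Reactants: 12 4,4'-dihydroxybenzophenone
Product: 13 4,4'-bis(methoxymethoxy)benzophenone
Conditions: NaH (2.4 equiv), DMF, 0 °C; MOMCl, 0 °C to rt
Reagents that add atoms: chloromethyl methyl ether, COCCl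
Why: Williamson-type O-alkylation of both phenoxides gives a ketone without acidic protons that can serve as the electrophile for an aryllithium.

Step 9
Reactants: 9 tert-butyl[(4-fluoro-2-{[4-(methoxymethoxy)phenyl]ethynyl}benzyl)oxy]dimethylsilane, 11 1-bromo-2,4-bis(methoxymethoxy)benzene, 13 4,4'-bis(methoxymethoxy)benzophenone
Product: 18 [4-({[tert-butyl(dimethyl)silyl]oxy}methyl)-2',4'-bis(methoxymethoxy)-3-{[4-(methoxymethoxy)phenyl]ethynyl}biphenyl-2-yl]bis[4-(methoxymethoxy)phenyl]methanol, via ring D aryllithium 14 (not isolated), via lithiated fluoroarene 15 (not isolated), via ring A aryne 16 (not isolated), via biaryllithium 17 (not isolated)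
Conditions: a) 11, t-BuLi (2 equiv per Br), THF, −78 °C; b) 9, lithium 2,2,6,6-tetramethylpiperidide (from 2,2,6,6-tetramethylpiperidine and n-BuLi), THF, −78 °C; c) solution from a) (about 2.5 equiv) added to b), −78 to −20 °C; d) 13 (excess over total organolithium), −78 °C to rt; aq NH4Cl
Reagents that add atoms: none
Why: Lithium 2,2,6,6-tetramethylpiperidide removes the ring A proton at C1, the most acidic because it lies between the fluorine on C2 and the sp carbon on C6, and the resulting 15 loses LiF on warming to give the C1–C2 aryne 16. Aryllithium 14 adds to 16 at C2, which forms the C2–C1' biaryl bond and leaves the charge at C1 in 17, and 17 then adds to the carbonyl group of 13 to form the bond from C1 to the carbinol carbon, the lithium alkoxide being protonated on work-up. The closest known reaction type is the three-component aryne coupling, in which an aryllithium adds to an aryne released from an ortho-lithiated haloarene and the new 2-biaryllithium is quenched by a carbonyl electrophile. No ring is closed and no stereocentre is formed. The step needs attack at C2 and not at C1, and this is secured by the inductively withdrawing alkynyl group on C6, which polarises the aryne so that the nucleophile enters at the distal, less hindered carbon and the carbanion develops beside the sp carbon, where the 2'-OMOM oxygen of ring D can also chelate lithium. An excess of 14 keeps 15 from adding to its own aryne, and 13 is charged in excess because surplus 14 consumes it as well.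

Step 10
Reactants: 18 [4-({[tert-butyl(dimethyl)silyl]oxy}methyl)-2',4'-bis(methoxymethoxy)-3-{[4-(methoxymethoxy)phenyl]ethynyl}biphenyl-2-yl]bis[4-(methoxymethoxy)phenyl]methanol
Product: 20 selaginellin F, via deprotected triaryl carbinol 19 (not isolated)
Conditions: 3 M aq HCl, THF, 45 °C; then aq NaHCO3 to pH 6–7
Reagents that add atoms: none
Why: Acid hydrolysis of the five aryl MOM acetals and the silyl ether gives carbinol 19, which ionises to the doubly 4-hydroxyphenyl-stabilised triarylmethyl cation and loses a phenolic proton on neutralisation to give the quinone methide (dehydration of a 4-hydroxytriaryl carbinol to a fuchsone).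

**Compound list**

1 | 4-iodophenol | Oc1ccc(I)cc1 | starting material
2 | 1-iodo-4-(methoxymethoxy)benzene | COCOc1ccc(I)cc1 | intermediate
3 | ethynyltrimethylsilane | C#C[Si](C)(C)C | starting material
4 | {[4-(methoxymethoxy)phenyl]ethynyl}trimethylsilane | COCOc1ccc(cc1)C#C[Si](C)(C)C | intermediate
5 | 1-ethynyl-4-(methoxymethoxy)benzene | COCOc1ccc(cc1)C#C | intermediate
6 | 2-bromo-4-fluorobenzaldehyde | O=Cc1ccc(F)cc1Br | starting material
7 | 4-fluoro-2-{[4-(methoxymethoxy)phenyl]ethynyl}benzaldehyde | O=Cc1ccc(F)cc1C#Cc1ccc(OCOC)cc1 | intermediate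
8 | (4-fluoro-2-{[4-(methoxymethoxy)phenyl]ethynyl}phenyl)methanol | OCc1ccc(F)cc1C#Cc1ccc(OCOC)cc1 | intermediate
9 | tert-butyl[(4-fluoro-2-{[4-(methoxymethoxy)phenyl]ethynyl}benzyl)oxy]dimethylsilane | Fc1ccc(CO[Si](C)(C)C(C)(C)C)c(C#Cc2ccc(OCOC)cc2)c1 | intermediate
10 | 4-bromoresorcinol (4-bromobenzene-1,3-diol) | Oc1ccc(Br)c(O)c1 | starting material
11 | 1-bromo-2,4-bis(methoxymethoxy)benzene | COCOc1ccc(Br)c(OCOC)c1 | intermediate
12 | 4,4'-dihydroxybenzophenone | O=C(c1ccc(O)cc1)c1ccc(O)cc1 | starting material
13 | 4,4'-bis(methoxymethoxy)benzophenone | O=C(c1ccc(OCOC)cc1)c1ccc(OCOC)cc1 | intermediate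
14 | 2,4-bis(methoxymethoxy)phenyllithium (ring D aryllithium) | [Li]c1ccc(OCOC)cc1OCOC | intermediate (not isolated)
15 | tert-butyl[(4-fluoro-3-lithio-2-{[4-(methoxymethoxy)phenyl]ethynyl}benzyl)oxy]dimethylsilane (lithium on ring A C1, between F and the alkynyl group) | Fc1ccc(CO[Si](C)(C)C(C)(C)C)c(C#Cc2ccc(OCOC)cc2)c1[Li] | intermediate (not isolated)
16 | tert-butyl[(3,4-didehydro-2-{[4-(methoxymethoxy)phenyl]ethynyl}benzyl)oxy]dimethylsilane (ring A C1–C2 aryne) | C1#CC(C#Cc2ccc(OCOC)cc2)=C(CO[Si](C)(C)C(C)(C)C)C=C1 | intermediate (not isolated)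
17 | [4-({[tert-butyl(dimethyl)silyl]oxy}methyl)-2',4'-bis(methoxymethoxy)-3-{[4-(methoxymethoxy)phenyl]ethynyl}biphenyl-2-yl]lithium | [Li]c1c(-c2ccc(OCOC)cc2OCOC)ccc(CO[Si](C)(C)C(C)(C)C)c1C#Cc1ccc(OCOC)cc1 | intermediate (not isolated)
18 | [4-({[tert-butyl(dimethyl)silyl]oxy}methyl)-2',4'-bis(methoxymethoxy)-3-{[4-(methoxymethoxy)phenyl]ethynyl}biphenyl-2-yl]bis[4-(methoxymethoxy)phenyl]methanol (fully protected triaryl carbinol) | OC(c1ccc(OCOC)cc1)(c1ccc(OCOC)cc1)c1c(-c2ccc(OCOC)cc2OCOC)ccc(CO[Si](C)(C)C(C)(C)C)c1C#Cc1ccc(OCOC)cc1 | intermediate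
19 | 2-[bis(4-hydroxyphenyl)(hydroxy)methyl]-4-(hydroxymethyl)-3-[(4-hydroxyphenyl)ethynyl]biphenyl-2',4'-diol | OC(c1ccc(O)cc1)(c1ccc(O)cc1)c1c(-c2ccc(O)cc2O)ccc(CO)c1C#Cc1ccc(O)cc1 | intermediate (not isolated)
20 | selaginellin F, 4-{[2',4'-dihydroxy-4-(hydroxymethyl)-3-[(4-hydroxyphenyl)ethynyl]biphenyl-2-yl](4-hydroxyphenyl)methylidene}cyclohexa-2,5-dien-1-one | O=C1C=CC(=C(c2ccc(O)cc2)c2c(-c3ccc(O)cc3O)ccc(CO)c2C#Cc2ccc(O)cc2)C=C1 | target

**Count**

Total steps: 10. Longest linear sequence: 8 steps (steps 1, 2, 3, 4, 5, 6, 9, 10).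

**Steps most likely to fail**

1. Step 9. Three things may go wrong: the aryllithium may add at C1 of the aryne and not at C2; lithiated fluoroarene 15 may add to its own aryne in competition with 14; and the congested C1 aryllithium may be protonated before it is captured by the electron-rich ketone. The fallback avoids the aryne and the hindered carbanion–ketone union. It sets out from fluoroarene 9 and returns at carbinol 18. The same cold lithiation of 9 (lithium 2,2,6,6-tetramethylpiperidide, THF, −78 °C) is quenched with CO2 before LiF is lost, which should give 3-({[tert-butyl(dimethyl)silyl]oxy}methyl)-6-fluoro-2-{[4-(methoxymethoxy)phenyl]ethynyl}benzoic acid F1. Treatment of F1 with excess ring D aryllithium 14 (from 11) in THF, −78 °C to rt, should displace the ortho fluoride by carboxylate-assisted nucleophilic aromatic substitution; since this is ipso attack, the aryl group can only enter at C2, giving 4-({[tert-butyl(dimethyl)silyl]oxy}methyl)-2',4'-bis(methoxymethoxy)-3-{[4-(methoxymethoxy)phenyl]ethynyl}biphenyl-2-carboxylic acid F2. Methylation (MeI, K2CO3, DMF) gives the methyl ester of that acid F3. Double addition of 4-(methoxymethoxy)phenyllithium F4, made from iodide 2 with t-BuLi at −78 °C, to ester F3 then delivers 18.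

2. Step 10. During the long acid exposure that five aryl acetals require, the freed benzylic hydroxyl may add across the electron-rich, acid-activated alkyne (hydroalkoxylation to an isochromene or phthalan), and deprotection may stall at partly protected stages. The fallback keeps the benzylic oxygen masked through the acid step by a protecting-group relay. It sets out from 18 and returns at 20. Bu4NF in THF at 0 °C removes only the silyl ether to give [4-(hydroxymethyl)-2',4'-bis(methoxymethoxy)-3-{[4-(methoxymethoxy)phenyl]ethynyl}biphenyl-2-yl]bis[4-(methoxymethoxy)phenyl]methanol F5. Ac2O, pyridine and catalytic DMAP acylate the primary hydroxyl while the hindered tertiary carbinol stays free, giving [2-{hydroxybis[4-(methoxymethoxy)phenyl]methyl}-2',4'-bis(methoxymethoxy)-3-{[4-(methoxymethoxy)phenyl]ethynyl}biphenyl-4-yl]methyl acetate F6. Aqueous HCl in THF then removes the acetals and forms the quinone methide with no aliphatic hydroxyl present, giving [2',4'-dihydroxy-2-[(4-hydroxyphenyl)(4-oxocyclohexa-2,5-dien-1-ylidene)methyl]-3-[(4-hydroxyphenyl)ethynyl]biphenyl-4-yl]methyl acetate F7. Brief methanolysis (K2CO3, MeOH, 0 °C, then pH 6 buffer) releases 20.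

3. Step 4. Oxidative dimerisation of the electron-rich terminal alkyne 5 may outrun the slower oxidative addition of the aryl bromide, so that the coupling stalls. The fallback moves the alkyne onto the aldehyde ring and lets the more reactive aryl iodide close the diarylalkyne. It sets out from bromide 6 and returns at aldehyde 7. Sonogashira coupling of 6 with excess ethynyltrimethylsilane 3 (Pd(PPh3)2Cl2, CuI, Et3N, 50 °C) should give 4-fluoro-2-[(trimethylsilyl)ethynyl]benzaldehyde F8. K2CO3 in MeOH then gives 2-ethynyl-4-fluorobenzaldehyde F9, and Sonogashira coupling of F9 with iodide 2 at rt gives 7.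

**Further compounds**

F1 | step 9 | 3-({[tert-butyl(dimethyl)silyl]oxy}methyl)-6-fluoro-2-{[4-(methoxymethoxy)phenyl]ethynyl}benzoic acid | OC(=O)c1c(F)ccc(CO[Si](C)(C)C(C)(C)C)c1C#Cc1ccc(OCOC)cc1
F2 | step 9 | 4-({[tert-butyl(dimethyl)silyl]oxy}methyl)-2',4'-bis(methoxymethoxy)-3-{[4-(methoxymethoxy)phenyl]ethynyl}biphenyl-2-carboxylic acid | OC(=O)c1c(-c2ccc(OCOC)cc2OCOC)ccc(CO[Si](C)(C)C(C)(C)C)c1C#Cc1ccc(OCOC)cc1
F3 | step 9 | methyl 4-({[tert-butyl(dimethyl)silyl]oxy}methyl)-2',4'-bis(methoxymethoxy)-3-{[4-(methoxymethoxy)phenyl]ethynyl}biphenyl-2-carboxylate | COC(=O)c1c(-c2ccc(OCOC)cc2OCOC)ccc(CO[Si](C)(C)C(C)(C)C)c1C#Cc1ccc(OCOC)cc1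
F4 | step 9 | 4-(methoxymethoxy)phenyllithium | [Li]c1ccc(OCOC)cc1
F5 | step 10 | [4-(hydroxymethyl)-2',4'-bis(methoxymethoxy)-3-{[4-(methoxymethoxy)phenyl]ethynyl}biphenyl-2-yl]bis[4-(methoxymethoxy)phenyl]methanol | OCc1ccc(-c2ccc(OCOC)cc2OCOC)c(C(O)(c2ccc(OCOC)cc2)c2ccc(OCOC)cc2)c1C#Cc1ccc(OCOC)cc1
F6 | step 10 | [2-{hydroxybis[4-(methoxymethoxy)phenyl]methyl}-2',4'-bis(methoxymethoxy)-3-{[4-(methoxymethoxy)phenyl]ethynyl}biphenyl-4-yl]methyl acetate | CC(=O)OCc1ccc(-c2ccc(OCOC)cc2OCOC)c(C(O)(c2ccc(OCOC)cc2)c2ccc(OCOC)cc2)c1C#Cc1ccc(OCOC)cc1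
F7 | step 10 | [2',4'-dihydroxy-2-[(4-hydroxyphenyl)(4-oxocyclohexa-2,5-dien-1-ylidene)methyl]-3-[(4-hydroxyphenyl)ethynyl]biphenyl-4-yl]methyl acetate | CC(=O)OCc1ccc(-c2ccc(O)cc2O)c(C(c2ccc(O)cc2)=C2C=CC(=O)C=C2)c1C#Cc1ccc(O)cc1
F8 | step 4 | 4-fluoro-2-[(trimethylsilyl)ethynyl]benzaldehyde | O=Cc1ccc(F)cc1C#C[Si](C)(C)C
F9 | step 4 | 2-ethynyl-4-fluorobenzaldehyde | O=Cc1ccc(F)cc1C#C
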